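**Plan**
1. Retrosynthetic cuts, in order: C23–C24 (Stille), the ring bond C17–C18 (alkenylzinc to aldehyde), the C1–O ester at C21, C7–C8 (alkenyl–allyl Stille); inside the fragments C20–C21, C10–C11, C5–C6 and C26=C27.
2. Forward: four fragments are made, the C18–C23 iodo-enynol 7, the C1–C7 stannane 15, the C8–C17 allylic chloride 26 and the C24–C30 dienylstannane 35. 15 and 26 give the C1–C17 acid 38, which is esterified with 7; C17 is unmasked and oxidised; the only ring, the 22-membered lactone, closes at C17–C18; desilylation and side-chain coupling finish.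
3. Enabling feature: C17 is a secondary allylic carbinol flanked inside the 22-membered lactone ring by the E-C18=C19 alkene, i.e. the adduct of a C18 alkenyl metal and a C17 aldehyde.
4. Stereocentres: C3 from the commercial (R)-hemiester 8; C5 by CBS reduction; C11 by Keck allylation with (R)-BINOL; C20 and C21 by Marshall propargylation with the (S)-mesylate 2 (anti); C17 by the (+)-DAIB-controlled ring closure.
5. Alkenes: E-C14=C15 by Johnson–Claisen rearrangement; E-C6=C7 and E-C22=C23 from E-alkenyl tin and silicon precursors; E-C18=C19 by syn hydroboration; Z-C24=C25 by trans-hydroalumination/iodination; Z-C26=C27 by Wittig reaction.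

Key step: step 25

Assumption: DAIB-catalysed alkenyl transfer from an alkenyl(ethyl)zinc is taken to follow the same facial rule as alkyl transfer from a dialkylzinc (the (2S)-ligand gives Si-face attack), so the (2R)-ligand, (+)-DAIB, is used for Re-face attack and the 17S carbinol.

Abbreviations: TBS = tert-butyldimethylsilyl; locants C1–C30 are those of the target (C1 lactone carbonyl, C21 lactone carbinol, C22–C30 side chain).

**Fragment C18–C23**

Step 1
Reactants: 1 (S)-but-3-yn-2-ol
Product: 2 (S)-but-3-yn-2-yl methanesulfonate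
Conditions: MsCl, Et3N, CH2Cl2, −78 to 0 °C
Reagents that add atoms: methanesulfonyl chloride, CS(=O)(=O)Cl
Why: O-sulfonylation of the secondary alcohol does not touch the stereocentre and gives the propargylic mesylate needed for the Marshall propargylation.

Step 2
Reactants: 3 (E)-3-(trimethylsilyl)prop-2-en-1-ol
Product: 4 (E)-3-(trimethylsilyl)prop-2-enal
Conditions: MnO2 (activated, excess), CH2Cl2, rt
Reagents that add atoms: none
Why: Allylic oxidation with MnO2 is chemoselective and keeps the E geometry; the volatile enal is used as a solution.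

Step 3
Reactants: 2 (S)-but-3-yn-2-yl methanesulfonate; 4 (E)-3-(trimethylsilyl)prop-2-enal
Product: 6 (3R,4R,E)-4-methyl-1-(trimethylsilyl)hex-1-en-5-yn-3-ol, via allenylzinc 5 (not isolated)
Conditions: Pd(OAc)2 (5 mol%), PPh3 (5 mol%), Et2Zn (3 equiv), THF, −78 to −20 °C; aq NH4Cl
Reagents that add atoms: none
Why: Marshall propargylation, in which zerovalent palladium displaces the mesylate anti (SN2') and Et2Zn gives the configurationally defined allenylzinc 5, whose cyclic SE2' addition to the enal transfers the mesylate chirality to C20 (R) and sets C21 anti to it.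

Step 4
Reactants: 6 (3R,4R,E)-4-methyl-1-(trimethylsilyl)hex-1-en-5-yn-3-ol
Product: 7 (3R,4R,E)-1-iodo-4-methylhex-1-en-5-yn-3-ol
Conditions: N-iodosuccinimide, (CF3)2CHOH, 0 °C, dark, short reaction time
Reagents that add atoms: N-iodosuccinimide, O=C1CCC(=O)N1I
Why: Iododesilylation of the alkenylsilane by ipso attack through a β-silyl cation should proceed with retention to the E-alkenyl iodide far faster than any iodination of the unactivated terminal alkyne.

**Fragment C1–C7**

Step 5
Reactants: 8 (R)-3-(TBSO)-5-methoxy-5-oxopentanoic acid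
Product: 9 1-tert-butyl 5-methyl (S)-3-(TBSO)pentanedioate
Conditions: tert-butyl 2,2,2-trichloroacetimidate, CH2Cl2–cyclohexane, rt
Reagents that add atoms: tert-butyl 2,2,2-trichloroacetimidate, CC(C)(C)OC(=N)C(Cl)(Cl)Cl
Why: Acid-free tert-butylation of the carboxylic acid (future C1) with the imidate differentiates the two termini without touching the silyl ether or the C3 stereocentre.

Step 6
Reactants: 9 1-tert-butyl 5-methyl (S)-3-(TBSO)pentanedioate
Product: 10 tert-butyl (S)-3-(TBSO)-5-[methoxy(methyl)amino]-5-oxopentanoate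
Conditions: MeNHOMe·HCl, i-PrMgCl, THF, −20 to 0 °C
Reagents that add atoms: N,O-dimethylhydroxylamine hydrochloride, CNOC.Cl
Why: The chloromagnesium amide of N,O-dimethylhydroxylamine aminolyses the methyl ester selectively, the hindered tert-butyl ester being inert, to give the Weinreb amide at the future C5.

Step 7
Reactants: 10 tert-butyl (S)-3-(TBSO)-5-[methoxy(methyl)amino]-5-oxopentanoate; 11 (E)-1,2-bis(tributylstannyl)ethene
Product: 13 tert-butyl (S,E)-3-(TBSO)-5-oxo-7-(tributylstannyl)hept-6-enoate, via stannylvinyllithium 12 (not isolated)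
Conditions: n-BuLi, THF, −78 °C (11 to 12); then 10, −78 °C; aq NH4Cl
Reagents that add atoms: none
Why: Tin–lithium exchange gives the E-stannylvinyllithium with retention, and its addition to the Weinreb amide stops at the chelated tetrahedral intermediate (Weinreb ketone synthesis), giving the E-β-stannyl enone.

Step 8
Reactants: 13 tert-butyl (S,E)-3-(TBSO)-5-oxo-7-(tributylstannyl)hept-6-enoate
Product: 14 tert-butyl (3S,5S,E)-3-(TBSO)-5-hydroxy-7-(tributylstannyl)hept-6-enoate
Conditions: (R)-2-methyl-CBS-oxazaborolidine (0.3 equiv), catecholborane, toluene, −78 °C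
Reagents that add atoms: none
Why: Corey–Bakshi–Shibata reduction with the alkenyl group as the large substituent; the (R)-catalyst delivers hydride to the face that gives 5S and hence the 3,5-anti diol pattern, and catecholborane at −78 °C leaves the alkenylstannane alone.

Step 9
Reactants: 14 tert-butyl (3S,5S,E)-3-(TBSO)-5-hydroxy-7-(tributylstannyl)hept-6-enoate
Product: 15 tert-butyl (3S,5S,E)-3,5-bis(TBSO)-7-(tributylstannyl)hept-6-enoate
Conditions: TBSCl, imidazole, DMF, rt
Reagents that add atoms: tert-butyldimethylsilyl chloride, CC(C)(C)[Si](C)(C)Cl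
Why: Silylation of the allylic alcohol under mildly basic conditions avoids protodestannylation of the alkenylstannane.

**Fragment C8–C17**

Step 10
Reactants: 16 3-(TBSO)propanal; 17 vinylmagnesium bromide (CH2=CHMgBr)
Product: 18 rac-5-(TBSO)pent-1-en-3-ol
Conditions: THF, −78 to 0 °C; aq NH4Cl
Reagents that add atoms: none
Why: Grignard 1,2-addition gives the allylic alcohol; its stereocentre is irrelevant because it becomes sp2 in the next step.

Step 11
Reactants: 18 rac-5-(TBSO)pent-1-en-3-ol; 19 triethyl orthoacetate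
Product: 21 ethyl (E)-7-(TBSO)hept-4-enoate, via ketene acetal 20 (not isolated)
Conditions: EtCO2H (cat.), neat 19, 140 °C, removal of EtOH
Reagents that add atoms: none
Why: Johnson–Claisen rearrangement through a chair transition state with the side chain equatorial gives the E-C14=C15 alkene and adds C11–C12.

Step 12
Reactants: 21 ethyl (E)-7-(TBSO)hept-4-enoate
Product: 22 (E)-7-(TBSO)hept-4-enal
Conditions: i-Bu2AlH (1.05 equiv), CH2Cl2, −78 °C; Rochelle salt
Reagents that add atoms: none
Why: Partial reduction of the ester at −78 °C stops at the aluminium hemiacetal, which releases the C11 aldehyde on work-up.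

Step 13
Reactants: 23 3-chloro-2-(chloromethyl)prop-1-ene
Product: 24 tributyl[2-(chloromethyl)prop-2-en-1-yl]stannane
Conditions: Bu3SnH, LiN(i-Pr)2, THF, 0 °C; then added to 23 (3 equiv), −78 °C
Reagents that add atoms: tributyltin hydride, CCCC[SnH](CCCC)CCCC
Why: Monosubstitution of the symmetrical allylic dichloride by the stannyl anion (SN2 and SN2' give the same product) gives the bifunctional allylstannane; excess dichloride suppresses double substitution.

Step 14
Reactants: 22 (E)-7-(TBSO)hept-4-enal; 24 tributyl[2-(chloromethyl)prop-2-en-1-yl]stannane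
Product: 25 (4S,7E)-10-(TBSO)-2-(chloromethyl)deca-1,7-dien-4-ol
Conditions: (R)-BINOL (20 mol%), Ti(OiPr)4 (10 mol%), 4 Å molecular sieves, CH2Cl2, −20 °C; aq NaHCO3
Reagents that add atoms: none
Why: Keck asymmetric allylation, in which the (R)-BINOL titanium complex directs the allyl group to the Re face of the aldehyde and so sets 11S, while the allylic chloride passes through intact as the later C8 electrophile.

Step 15
Reactants: 25 (4S,7E)-10-(TBSO)-2-(chloromethyl)deca-1,7-dien-4-ol
Product: 26 (4S,7E)-4,10-bis(TBSO)-2-(chloromethyl)deca-1,7-diene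
Conditions: TBSOTf, 2,6-lutidine, CH2Cl2, −78 °C
Reagents that add atoms: tert-butyldimethylsilyl trifluoromethanesulfonate, CC(C)(C)[Si](C)(C)OS(=O)(=O)C(F)(F)F
Why: Silylation with the triflate and a hindered base at low temperature protects the C11 hydroxyl without displacing the allylic chloride.

**Fragment C24–C30**

Step 16
Reactants: 27 but-2-yn-1-ol
Product: 29 (Z)-3-iodobut-2-en-1-ol, via alkenylalanate 28 (not isolated)
Conditions: NaAlH2(OCH2CH2OMe)2, THF, 0 °C to rt; EtOAc; then I2, THF, −78 to 0 °C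
Reagents that add atoms: iodine, II
Why: Hydroxyl-directed trans-hydroalumination places aluminium on C24 cis to the carbinol carbon, and iodinolysis with retention gives the Z-iodoalkene that fixes the C24=C25 geometry.

Step 17
Reactants: 29 (Z)-3-iodobut-2-en-1-ol
Product: 30 (Z)-3-iodobut-2-enal
Conditions: MnO2, CH2Cl2, rt, dark
Reagents that add atoms: none
Why: Neutral allylic oxidation with MnO2 gives the enal without Z-to-E isomerisation if light and acid are excluded and the product is used at once.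

Step 18
Reactants: 30 (Z)-3-iodobut-2-enal; 31 (but-3-en-1-yl)triphenylphosphonium bromide
Product: 33 (2Z,4Z)-2-iodoocta-2,4,7-triene, via ylide 32 (not isolated)
Conditions: NaN(SiMe3)2, THF, −78 °C (31 to 32); then 30, −78 to 0 °C
Reagents that add atoms: none
Why: Wittig reaction of the non-stabilised ylide under lithium-free conditions is kinetically Z-selective and sets Z-C26=C27 while adding C27–C30.

Step 19
Reactants: 33 (2Z,4Z)-2-iodoocta-2,4,7-triene
Product: 35 tributyl[(2Z,4Z)-octa-2,4,7-trien-2-yl]stannane, via dienyllithium 34 (not isolated)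
Conditions: t-BuLi (2 equiv), Et2O, −78 °C; then Bu3SnCl, −78 °C to rt
Reagents that add atoms: tributyltin chloride, CCCC[Sn](Cl)(CCCC)CCCC
Why: Iodine–lithium exchange at −78 °C is faster than deprotonation of the skipped diene and gives a configurationally stable alkenyllithium, which is stannylated with retention.

**Assembly, ring closure and end game**

Step 20
Reactants: 15 tert-butyl (3S,5S,E)-3,5-bis(TBSO)-7-(tributylstannyl)hept-6-enoate; 26 (4S,7E)-4,10-bis(TBSO)-2-(chloromethyl)deca-1,7-diene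
Product: 36 tert-butyl (3S,5S,6E,11S,14E)-3,5,11,17-tetrakis(TBSO)-9-methylideneheptadeca-6,14-dienoate
Conditions: Pd2(dba)3 (5 mol%), AsPh3 (20 mol%), NMP, 40 °C
Reagents that add atoms: none
Why: Stille coupling of an alkenylstannane with an allylic chloride forms C7–C8 with retention of the E-C6=C7 geometry; the 2-substituted allylpalladium has two equivalent CH2 termini, so no regiochemical question arises.

Step 21
Reactants: 36 tert-butyl (3S,5S,6E,11S,14E)-3,5,11,17-tetrakis(TBSO)-9-methylideneheptadeca-6,14-dienoate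
Product: 38 (3S,5S,6E,11S,14E)-3,5,11,17-tetrakis(TBSO)-9-methylideneheptadeca-6,14-dienoic acid, via trimethylsilyl ester 37 (not isolated)
Conditions: TMSOTf, 2,6-lutidine, CH2Cl2, 0 °C; pH 7 buffer
Reagents that add atoms: none
Why: Silyl triflate-mediated cleavage of the tert-butyl ester (loss of isobutene) gives the silyl ester, which hydrolyses on work-up, under buffered non-protic conditions that silyl ethers tolerate.

Step 22
Reactants: 38 (3S,5S,6E,11S,14E)-3,5,11,17-tetrakis(TBSO)-9-methylideneheptadeca-6,14-dienoic acid; 7 (3R,4R,E)-1-iodo-4-methylhex-1-en-5-yn-3-ol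
Product: 40 (3R,4R,E)-1-iodo-4-methylhex-1-en-5-yn-3-yl (3S,5S,6E,11S,14E)-3,5,11,17-tetrakis(TBSO)-9-methylideneheptadeca-6,14-dienoate, via mixed anhydride 39 (not isolated)
Conditions: 2,4,6-Cl3C6H2COCl, Et3N, THF, rt; then 7, DMAP, toluene, rt
Reagents that add atoms: none
Why: Yamaguchi esterification acylates the hindered secondary C21 alcohol with retention at room temperature, where β-elimination of the C3 silyloxy group is not expected, and the alkyne and iodoalkene are inert.

Step 23
Reactants: 40 (3R,4R,E)-1-iodo-4-methylhex-1-en-5-yn-3-yl (3S,5S,6E,11S,14E)-3,5,11,17-tetrakis(TBSO)-9-methylideneheptadeca-6,14-dienoate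
Product: 41 (3R,4R,E)-1-iodo-4-methylhex-1-en-5-yn-3-yl (3S,5S,6E,11S,14E)-3,5,11-tris(TBSO)-17-hydroxy-9-methylideneheptadeca-6,14-dienoate
Conditions: HF·pyridine, pyridine, THF, 0 °C, monitored
Reagents that add atoms: none
Why: Buffered HF·pyridine should cleave the unhindered primary silyl ether at C17 much faster than the three secondary ones.

Step 24
Reactants: 41 (3R,4R,E)-1-iodo-4-methylhex-1-en-5-yn-3-yl (3S,5S,6E,11S,14E)-3,5,11-tris(TBSO)-17-hydroxy-9-methylideneheptadeca-6,14-dienoate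
Product: 42 (3R,4R,E)-1-iodo-4-methylhex-1-en-5-yn-3-yl (3S,5S,6E,11S,14E)-3,5,11-tris(TBSO)-9-methylidene-17-oxoheptadeca-6,14-dienoate
Conditions: Dess–Martin periodinane, NaHCO3, CH2Cl2, 0 °C to rt; filtered and used at once
Reagents that add atoms: none
Why: Buffered Dess–Martin oxidation gives the β,γ-unsaturated C17 aldehyde under neutral conditions that should not move the C14=C15 alkene into conjugation.

Step 25
Reactants: 42 (3R,4R,E)-1-iodo-4-methylhex-1-en-5-yn-3-yl (3S,5S,6E,11S,14E)-3,5,11-tris(TBSO)-9-methylidene-17-oxoheptadeca-6,14-dienoate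
Product: 45 (4S,6S,7E,12S,15E,18S,19E,21R,22R)-4,6,12-tris(TBSO)-18-hydroxy-22-[(E)-2-iodoethenyl]-21-methyl-10-methylideneoxacyclodocosa-7,15,19-trien-2-one, via alkenylborane 43 (not isolated), via alkenylzinc 44 (not isolated)
Conditions: Cy2BH (1.1 equiv, freshly made from BH3·SMe2 and cyclohexene), toluene–hexane, 0 °C to rt; solution added over 8 h to Et2Zn (3 equiv) and (+)-DAIB (10 mol%) in hexane, 0 °C, final 0.003 M; aq NH4Cl
Reagents that add atoms: none
Why: Syn hydroboration of the terminal C18≡C19 alkyne with Cy2BH gives the E-alkenylborane 43, boron-to-zinc exchange with Et2Zn gives the alkenyl(ethyl)zinc 44, and the zinc alkoxide of (+)-DAIB binds the C17 aldehyde and delivers the alkenyl group to it. The closest known reaction type is the amino-alcohol-catalysed addition of alkenylzinc reagents to aldehydes in its ring-forming version, which has given macrocyclic allylic alcohols including macrolactones. The 22-membered ring closes by end-to-end 1,2-addition of C18 to the C17 carbonyl (exo-trig attack), with slow addition at high dilution favouring closure over oligomerisation. The new C17 stereocentre is set by the chiral zinc amino alkoxide, which exposes the Re face of the aldehyde and so gives the 17S carbinol, and the E geometry of C18=C19 follows from syn addition of B–H. The step needs the borane to take the terminal alkyne in preference to the aldehyde, the 1,1-disubstituted C9 alkene, the two E-alkenes and the iodoalkene, which the bulk of Cy2BH, its near-stoichiometric use at 0 °C and the much higher rate of terminal-alkyne hydroboration secure. The ester, silyl ethers and alkenyl iodide are inert to the mild organozinc, and the side chain is attached later because its terminal vinyl group would compete for the borane.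

Step 26
Reactants: 45 (4S,6S,7E,12S,15E,18S,19E,21R,22R)-4,6,12-tris(TBSO)-18-hydroxy-22-[(E)-2-iodoethenyl]-21-methyl-10-methylideneoxacyclodocosa-7,15,19-trien-2-one
Product: 46 (4S,6S,7E,12S,15E,18S,19E,21R,22R)-4,6,12,18-tetrahydroxy-22-[(E)-2-iodoethenyl]-21-methyl-10-methylideneoxacyclodocosa-7,15,19-trien-2-one
Conditions: HF·pyridine (excess), pyridine, THF, 0 °C to rt
Reagents that add atoms: none
Why: Buffered fluoride cleaves the three secondary silyl ethers before the acid-labile triene is present, so the sensitive allylic ester next to a triene is never exposed to HF.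

Step 27
Reactants: 46 (4S,6S,7E,12S,15E,18S,19E,21R,22R)-4,6,12,18-tetrahydroxy-22-[(E)-2-iodoethenyl]-21-methyl-10-methylideneoxacyclodocosa-7,15,19-trien-2-one; 35 tributyl[(2Z,4Z)-octa-2,4,7-trien-2-yl]stannane
Product: 47 (4S,6S,7E,12S,15E,18S,19E,21R,22S)-4,6,12,18-tetrahydroxy-21-methyl-10-methylidene-22-[(1E,3Z,5Z)-3-methylnona-1,3,5,8-tetraen-1-yl]oxacyclodocosa-7,15,19-trien-2-one
Conditions: Pd(PPh3)4 (10 mol%), copper thiophene-2-carboxylate CuO2CC4H3S (1.5 equiv), [Bu4N][Ph2PO2] (1.5 equiv), DMF, rt, dark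
Reagents that add atoms: none
Why: Copper-promoted Stille coupling, in which tin-to-copper exchange is driven by the phosphinate tin scavenger and the alkenylcopper passes its group to the alkenylpalladium iodide formed from zerovalent palladium, joins C23–C24 with retention of all alkene geometries under neutral conditions that tolerate the four free hydroxyls.

**Compound list**
1 | (S)-but-3-yn-2-ol | C[C@H](O)C#C | starting material
2 | (S)-but-3-yn-2-yl methanesulfonate | C[C@H](OS(C)(=O)=O)C#C | intermediate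
3 | (E)-3-(trimethylsilyl)prop-2-en-1-ol | C[Si](C)(C)/C=C/CO | starting material
4 | (E)-3-(trimethylsilyl)prop-2-enal | C[Si](C)(C)/C=C/C=O | intermediate
5 | (aR)-buta-1,2-dien-1-yl(ethyl)zinc | [H]C(C)=[C@@]=C([H])[Zn]CC | intermediate (not isolated)
6 | (3R,4R,E)-4-methyl-1-(trimethylsilyl)hex-1-en-5-yn-3-ol | C[Si](C)(C)/C=C/[C@H](O)[C@H](C)C#C | intermediate
7 | (3R,4R,E)-1-iodo-4-methylhex-1-en-5-yn-3-ol (C18–C23) | I/C=C/[C@H](O)[C@H](C)C#C | intermediate
8 | (R)-3-(TBSO)-5-methoxy-5-oxopentanoic acid | COC(=O)C[C@H](O[Si](C)(C)C(C)(C)C)CC(=O)O | starting material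
9 | 1-tert-butyl 5-methyl (S)-3-(TBSO)pentanedioate | CC(C)(C)OC(=O)C[C@@H](O[Si](C)(C)C(C)(C)C)CC(=O)OC | intermediate
10 | tert-butyl (S)-3-(TBSO)-5-[methoxy(methyl)amino]-5-oxopentanoate | CC(C)(C)OC(=O)C[C@@H](O[Si](C)(C)C(C)(C)C)CC(=O)N(C)OC | intermediate
11 | (E)-1,2-bis(tributylstannyl)ethene | CCCC[Sn](CCCC)(CCCC)/C=C/[Sn](CCCC)(CCCC)CCCC | starting material
12 | (E)-[2-(tributylstannyl)ethenyl]lithium | [Li]/C=C/[Sn](CCCC)(CCCC)CCCC | intermediate (not isolated)
13 | tert-butyl (S,E)-3-(TBSO)-5-oxo-7-(tributylstannyl)hept-6-enoate | CC(C)(C)OC(=O)C[C@@H](O[Si](C)(C)C(C)(C)C)CC(=O)/C=C/[Sn](CCCC)(CCCC)CCCC | intermediate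
14 | tert-butyl (3S,5S,E)-3-(TBSO)-5-hydroxy-7-(tributylstannyl)hept-6-enoate | CC(C)(C)OC(=O)C[C@@H](O[Si](C)(C)C(C)(C)C)C[C@H](O)/C=C/[Sn](CCCC)(CCCC)CCCC | intermediate
15 | tert-butyl (3S,5S,E)-3,5-bis(TBSO)-7-(tributylstannyl)hept-6-enoate (C1–C7) | CC(C)(C)OC(=O)C[C@@H](O[Si](C)(C)C(C)(C)C)C[C@H](O[Si](C)(C)C(C)(C)C)/C=C/[Sn](CCCC)(CCCC)CCCC | intermediate
16 | 3-(TBSO)propanal | O=CCCO[Si](C)(C)C(C)(C)C | starting material
17 | vinylmagnesium bromide | C=C[Mg]Br | starting material
18 | rac-5-(TBSO)pent-1-en-3-ol | C=CC(O)CCO[Si](C)(C)C(C)(C)C | intermediate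
19 | triethyl orthoacetate | CCOC(C)(OCC)OCC | starting material
20 | tert-butyl{[3-(1-ethoxyethenyloxy)pent-4-en-1-yl]oxy}dimethylsilane (ketene acetal) | C=C(OCC)OC(C=C)CCO[Si](C)(C)C(C)(C)C | intermediate (not isolated)
21 | ethyl (E)-7-(TBSO)hept-4-enoate | CCOC(=O)CC/C=C/CCO[Si](C)(C)C(C)(C)C | intermediate
22 | (E)-7-(TBSO)hept-4-enal | O=CCC/C=C/CCO[Si](C)(C)C(C)(C)C | intermediate
23 | 3-chloro-2-(chloromethyl)prop-1-ene | C=C(CCl)CCl | starting material
24 | tributyl[2-(chloromethyl)prop-2-en-1-yl]stannane | C=C(CCl)C[Sn](CCCC)(CCCC)CCCC | intermediate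
25 | (4S,7E)-10-(TBSO)-2-(chloromethyl)deca-1,7-dien-4-ol | ClCC(=C)C[C@@H](O)CC/C=C/CCO[Si](C)(C)C(C)(C)C | intermediate
26 | (4S,7E)-4,10-bis(TBSO)-2-(chloromethyl)deca-1,7-diene (C8–C17) | ClCC(=C)C[C@@H](O[Si](C)(C)C(C)(C)C)CC/C=C/CCO[Si](C)(C)C(C)(C)C | intermediate
27 | but-2-yn-1-ol | CC#CCO | starting material
28 | sodium cyclic (Z)-alkenylalanate of but-2-yn-1-ol, bis(2-methoxyethoxy) on aluminium | CC1=CCO[Al-]1(OCCOC)OCCOC.[Na+] | intermediate (not isolated)
29 | (Z)-3-iodobut-2-en-1-ol | C/C(I)=C/CO | intermediate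
30 | (Z)-3-iodobut-2-enal | C/C(I)=C/C=O | intermediate
31 | (but-3-en-1-yl)triphenylphosphonium bromide | C=CCC[P+](c1ccccc1)(c1ccccc1)c1ccccc1.[Br-] | starting material
32 | but-3-enylidene(triphenyl)phosphorane | C=CCC=P(c1ccccc1)(c1ccccc1)c1ccccc1 | intermediate (not isolated)
33 | (2Z,4Z)-2-iodoocta-2,4,7-triene | C/C(I)=C/C=C\CC=C | intermediate
34 | (2E,4Z)-octa-2,4,7-trien-2-yllithium | C/C([Li])=C/C=C\CC=C | intermediate (not isolated)
35 | tributyl[(2Z,4Z)-octa-2,4,7-trien-2-yl]stannane (C24–C30) | CCCC[Sn](CCCC)(CCCC)/C(C)=C\C=C/CC=C | intermediate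
36 | tert-butyl (3S,5S,6E,11S,14E)-3,5,11,17-tetrakis(TBSO)-9-methylideneheptadeca-6,14-dienoate | CC(C)(C)OC(=O)C[C@@H](O[Si](C)(C)C(C)(C)C)C[C@H](O[Si](C)(C)C(C)(C)C)/C=C/CC(=C)C[C@@H](O[Si](C)(C)C(C)(C)C)CC/C=C/CCO[Si](C)(C)C(C)(C)C | intermediate
37 | trimethylsilyl ester of acid 38 | C[Si](C)(C)OC(=O)C[C@@H](O[Si](C)(C)C(C)(C)C)C[C@H](O[Si](C)(C)C(C)(C)C)/C=C/CC(=C)C[C@@H](O[Si](C)(C)C(C)(C)C)CC/C=C/CCO[Si](C)(C)C(C)(C)C | intermediate (not isolated)
38 | (3S,5S,6E,11S,14E)-3,5,11,17-tetrakis(TBSO)-9-methylideneheptadeca-6,14-dienoic acid (C1–C17) | OC(=O)C[C@@H](O[Si](C)(C)C(C)(C)C)C[C@H](O[Si](C)(C)C(C)(C)C)/C=C/CC(=C)C[C@@H](O[Si](C)(C)C(C)(C)C)CC/C=C/CCO[Si](C)(C)C(C)(C)C | intermediate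
39 | mixed anhydride of 38 and 2,4,6-trichlorobenzoic acid | Clc1cc(Cl)c(C(=O)OC(=O)C[C@@H](O[Si](C)(C)C(C)(C)C)C[C@H](O[Si](C)(C)C(C)(C)C)/C=C/CC(=C)C[C@@H](O[Si](C)(C)C(C)(C)C)CC/C=C/CCO[Si](C)(C)C(C)(C)C)c(Cl)c1 | intermediate (not isolated)
40 | (3R,4R,E)-1-iodo-4-methylhex-1-en-5-yn-3-yl (3S,5S,6E,11S,14E)-3,5,11,17-tetrakis(TBSO)-9-methylideneheptadeca-6,14-dienoate | I/C=C/[C@H](OC(=O)C[C@@H](O[Si](C)(C)C(C)(C)C)C[C@H](O[Si](C)(C)C(C)(C)C)/C=C/CC(=C)C[C@@H](O[Si](C)(C)C(C)(C)C)CC/C=C/CCO[Si](C)(C)C(C)(C)C)[C@H](C)C#C | intermediate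
41 | (3R,4R,E)-1-iodo-4-methylhex-1-en-5-yn-3-yl (3S,5S,6E,11S,14E)-3,5,11-tris(TBSO)-17-hydroxy-9-methylideneheptadeca-6,14-dienoate | I/C=C/[C@H](OC(=O)C[C@@H](O[Si](C)(C)C(C)(C)C)C[C@H](O[Si](C)(C)C(C)(C)C)/C=C/CC(=C)C[C@@H](O[Si](C)(C)C(C)(C)C)CC/C=C/CCO)[C@H](C)C#C | intermediate
42 | (3R,4R,E)-1-iodo-4-methylhex-1-en-5-yn-3-yl (3S,5S,6E,11S,14E)-3,5,11-tris(TBSO)-9-methylidene-17-oxoheptadeca-6,14-dienoate (seco ynal ester, key-step precursor) | I/C=C/[C@H](OC(=O)C[C@@H](O[Si](C)(C)C(C)(C)C)C[C@H](O[Si](C)(C)C(C)(C)C)/C=C/CC(=C)C[C@@H](O[Si](C)(C)C(C)(C)C)CC/C=C/CC=O)[C@H](C)C#C | intermediate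
43 | E-C18 alkenyl(dicyclohexyl)borane of 42 | I/C=C/[C@H](OC(=O)C[C@@H](O[Si](C)(C)C(C)(C)C)C[C@H](O[Si](C)(C)C(C)(C)C)/C=C/CC(=C)C[C@@H](O[Si](C)(C)C(C)(C)C)CC/C=C/CC=O)[C@H](C)/C=C/B(C1CCCCC1)C1CCCCC1 | intermediate (not isolated)
44 | E-C18 alkenyl(ethyl)zinc of 42 | I/C=C/[C@H](OC(=O)C[C@@H](O[Si](C)(C)C(C)(C)C)C[C@H](O[Si](C)(C)C(C)(C)C)/C=C/CC(=C)C[C@@H](O[Si](C)(C)C(C)(C)C)CC/C=C/CC=O)[C@H](C)/C=C/[Zn]CC | intermediate (not isolated)
45 | (4S,6S,7E,12S,15E,18S,19E,21R,22R)-4,6,12-tris(TBSO)-18-hydroxy-22-[(E)-2-iodoethenyl]-21-methyl-10-methylideneoxacyclodocosa-7,15,19-trien-2-one (key-step product) | I/C=C/[C@@H]1OC(=O)C[C@@H](O[Si](C)(C)C(C)(C)C)C[C@H](O[Si](C)(C)C(C)(C)C)/C=C/CC(=C)C[C@@H](O[Si](C)(C)C(C)(C)C)CC/C=C/C[C@H](O)/C=C/[C@H]1C | intermediate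
46 | (4S,6S,7E,12S,15E,18S,19E,21R,22R)-4,6,12,18-tetrahydroxy-22-[(E)-2-iodoethenyl]-21-methyl-10-methylideneoxacyclodocosa-7,15,19-trien-2-one | I/C=C/[C@@H]1OC(=O)C[C@@H](O)C[C@H](O)/C=C/CC(=C)C[C@@H](O)CC/C=C/C[C@H](O)/C=C/[C@H]1C | intermediate
47 | (4S,6S,7E,12S,15E,18S,19E,21R,22S)-4,6,12,18-tetrahydroxy-21-methyl-10-methylidene-22-[(1E,3Z,5Z)-3-methylnona-1,3,5,8-tetraen-1-yl]oxacyclodocosa-7,15,19-trien-2-one (CNP0297533.1) | C=CC\C=C/C=C(C)\C=C\[C@@H]1OC(=O)C[C@@H](O)C[C@H](O)/C=C/CC(=C)C[C@@H](O)CC/C=C/C[C@H](O)/C=C/[C@H]1C | target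

**Step count**
Total: 27 steps. Longest linear sequence: 13 steps (8 → 9 → 10 → 13 → 14 → 15 → 36 → 38 → 40 → 41 → 42 → 45 → 46 → 47; the branch from 16 is equally long).

**Steps most likely to fail**

Step 25. The ring-closing addition may lose out to intermolecular addition or to ethyl transfer. The β,γ-unsaturated aldehyde may isomerise into conjugation before it is consumed. Face selection by the ligand may be eroded by the resident C20 and C21 stereocentres (mismatched double stereodifferentiation). The fallback corrects the C17 configuration by reduction instead of addition; it sets out from 42 and comes back at 45. Compound 42 is cyclised by the same hydroboration and boron–zinc exchange but with achiral 2-(dimethylamino)ethanol, which should give 45 mixed with its C17 epimer, the (18R)-configured macrocyclic allylic alcohol F1. Dess–Martin oxidation of the mixture should give the macrocyclic C17 ketone (4S,6S,7E,12S,15E,19E,21R,22R)-4,6,12-tris(TBSO)-22-[(E)-2-iodoethenyl]-21-methyl-10-methylideneoxacyclodocosa-7,15,19-triene-2,18-dione F2. CBS reduction of F2 with (R)-2-methyl-CBS-oxazaborolidine and catecholborane at −78 °C, with the C18=C19 alkenyl group as the large substituent, should return 45.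

Step 27. The α-methyl dienylstannane 35 may protodestannylate or isomerise from Z to E, and tin-to-copper transfer at its substituted carbon may be slow. The fallback reverses the polarity of the coupling; it sets out from 46 and comes back at 47. Compound 46 is treated with Me3SnSnMe3 and Pd(PPh3)4 to give the macrocyclic E-alkenyl(trimethyl)stannane, (4S,6S,7E,12S,15E,18S,19E,21R,22R)-4,6,12,18-tetrahydroxy-21-methyl-10-methylidene-22-[(E)-2-(trimethylstannyl)ethenyl]oxacyclodocosa-7,15,19-trien-2-one F3. Stille coupling of F3 with the dienyl iodide 33 (Pd2(dba)3, AsPh3, NMP, rt) should give 47, and step 19 is then not needed.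

Step 20. Transfer of the γ-silyloxy alkenyl group from tin to the hindered 2-substituted allylpalladium chloride may be slow, so that β-hydride loss from the allyl complex to a diene and protodestannylation of 15 compete. The fallback also reverses the polarity; it sets out from 15 and 26 and comes back at 36. Iododestannylation of 15 (I2, CH2Cl2, 0 °C) gives the E-alkenyl iodide tert-butyl (3S,5S,E)-3,5-bis(TBSO)-7-iodohept-6-enoate F4. Displacement of the chloride of 26 with Bu3SnLi (THF, −78 °C) gives the allylstannane tributyl[(4S,7E)-4,10-bis(TBSO)-2-methylidenedec-7-en-1-yl]stannane F5. Stille coupling of F4 with F5 (Pd2(dba)3, P(2-furyl)3, NMP) should give 36, oxidative addition to the alkenyl iodide and allyl transfer from tin both being fast.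

**Further compounds**
F1 | step 25 | (4S,6S,7E,12S,15E,18R,19E,21R,22R)-4,6,12-tris(TBSO)-18-hydroxy-22-[(E)-2-iodoethenyl]-21-methyl-10-methylideneoxacyclodocosa-7,15,19-trien-2-one (C17 epimer of 45) | I/C=C/[C@@H]1OC(=O)C[C@@H](O[Si](C)(C)C(C)(C)C)C[C@H](O[Si](C)(C)C(C)(C)C)/C=C/CC(=C)C[C@@H](O[Si](C)(C)C(C)(C)C)CC/C=C/C[C@@H](O)/C=C/[C@H]1C
F2 | step 25 | (4S,6S,7E,12S,15E,19E,21R,22R)-4,6,12-tris(TBSO)-22-[(E)-2-iodoethenyl]-21-methyl-10-methylideneoxacyclodocosa-7,15,19-triene-2,18-dione | I/C=C/[C@@H]1OC(=O)C[C@@H](O[Si](C)(C)C(C)(C)C)C[C@H](O[Si](C)(C)C(C)(C)C)/C=C/CC(=C)C[C@@H](O[Si](C)(C)C(C)(C)C)CC/C=C/CC(=O)/C=C/[C@H]1C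
F3 | step 27 | (4S,6S,7E,12S,15E,18S,19E,21R,22R)-4,6,12,18-tetrahydroxy-21-methyl-10-methylidene-22-[(E)-2-(trimethylstannyl)ethenyl]oxacyclodocosa-7,15,19-trien-2-one | C[Sn](C)(C)/C=C/[C@@H]1OC(=O)C[C@@H](O)C[C@H](O)/C=C/CC(=C)C[C@@H](O)CC/C=C/C[C@H](O)/C=C/[C@H]1C
F4 | step 20 | tert-butyl (3S,5S,E)-3,5-bis(TBSO)-7-iodohept-6-enoate | CC(C)(C)OC(=O)C[C@@H](O[Si](C)(C)C(C)(C)C)C[C@H](O[Si](C)(C)C(C)(C)C)/C=C/I
F5 | step 20 | tributyl[(4S,7E)-4,10-bis(TBSO)-2-methylidenedec-7-en-1-yl]stannane | CCCC[Sn](CCCC)(CCCC)CC(=C)C[C@@H](O[Si](C)(C)C(C)(C)C)CC/C=C/CCO[Si](C)(C)C(C)(C)C
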